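**Plan**
- Retrosynthesis: the C7 phenol is masked as a MOM ether and the C4 ketone is taken back to an alcohol; ring C is then cut at O1–C8a, which gives an open-chain 1,3-diol with a C8a–Br bond.
- The diol comes from a 1,3-diketone cut at C2–C3 into a ring A methyl ketone and a chromene ester; the prenyl C–C bonds at C6 and C8 go back to C–I bonds, and the pyran ring of the chromene to an aryl propargyl ether.
- Forward: ring A is iodinated, protected and prenylated; the dimethylpyran ring is closed on the ring B ester; the halves are joined at C2–C3; both carbonyls are reduced; ring C is closed last; C4 is re-oxidised and the phenol freed.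
- Enabling feature: O1 is an aryl alkyl ether oxygen bridging the benzylic stereocentre C2 and C8a of ring A. C8a is ortho to C4a, so a C2 alkoxide held by the C3–C4–C4a tether can be joined to a C8a–Br bond in a six-membered closure that never breaks the C2–O bond.
- Stereochemistry: C2 (S) is set by transfer hydrogenation of the diketone with RuCl[(S,S)-TsDPEN](p-cymene); the C4 carbinol formed alongside is temporary and is erased by oxidation.

Key step: step 8

Remark: C4 ends as a ketone, so its carbinol configuration is free; the anti (1S,3S)-diol is carried because one catalyst sets both centres and mis-set centres should end up in the syn diastereomers, which can be separated.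

**Step 1**
Reactants: 1 1-(2-bromo-4-hydroxyphenyl)ethanone
Product: 3 1-(2-bromo-4-hydroxy-3,5-diiodophenyl)ethanone, via 5-iodo phenol 2 (not isolated)
Conditions: NIS (2.2 equiv), TsOH·H2O (10 mol %), MeCN, rt → 40 °C
Reagents that add atoms: N-iodosuccinimide, O=C1CCC(=O)N1I
Why: Electrophilic aromatic iodination is directed by the phenol OH to its two ortho positions C3 and C5 (para is blocked by the acetyl group), the less hindered C5 reacting first.

**Step 2**
Reactants: 3 1-(2-bromo-4-hydroxy-3,5-diiodophenyl)ethanone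
Product: 4 1-[2-bromo-3,5-diiodo-4-(methoxymethoxy)phenyl]ethanone
Conditions: MOMCl, i-Pr2NEt, CH2Cl2, 0 °C → rt
Reagents that add atoms: chloromethyl methyl ether, COCCl
Why: Base-mediated O-alkylation (MOM ether formation) with the very reactive chloromethyl ether should overcome the hindrance of the two ortho iodine atoms and masks the acidic phenol for the organometallic and basic steps that follow.

**Step 3**
Reactants: 4 1-[2-bromo-3,5-diiodo-4-(methoxymethoxy)phenyl]ethanone; 5 tributyl(3-methylbut-2-enyl)stannane
Product: 7 1-[2-bromo-4-(methoxymethoxy)-3,5-bis(3-methylbut-2-enyl)phenyl]ethanone, via mono-prenyl iodide 6 (not isolated)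
Conditions: 5 (2.5 equiv), Pd2(dba)3 (5 mol %), AsPh3 (20 mol %), DMF, 60 °C
Reagents that add atoms: none
Why: In this double Stille cross-coupling zerovalent palladium should insert into the two C–I bonds much faster than into the C–Br bond, and the allylpalladium intermediate should couple through its unsubstituted CH2 terminus, giving linear prenyl groups and keeping the bromide for step 8.

**Step 4**
Reactants: 8 methyl 4-hydroxybenzoate; 9 3-chloro-3-methylbut-1-yne
Product: 10 methyl 4-[(2-methylbut-3-yn-2-yl)oxy]benzoate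
Conditions: K2CO3, KI, CuI (cat.), acetone, reflux
Reagents that add atoms: none
Why: Copper-assisted O-alkylation of the phenoxide with the tertiary propargylic chloride is the standard entry to aryl 1,1-dimethylpropargyl ethers.

**Step 5**
Reactants: 10 methyl 4-[(2-methylbut-3-yn-2-yl)oxy]benzoate
Product: 14 methyl 2,2-dimethyl-2H-chromene-6-carboxylate, via allenyl dienone 11 (not isolated), via ortho-allenylphenol 12 (not isolated), via ortho-quinone methide 13 (not isolated)
Conditions: N,N-diethylaniline, 190 °C
Reagents that add atoms: none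
Why: A thermal aromatic propargyl Claisen rearrangement, tautomerisation, 1,5-hydrogen shift and 6π oxa-electrocyclisation should close the 2,2-dimethylpyran ring at either of the two equivalent ortho positions.

**Step 6**
Reactants: 7 1-[2-bromo-4-(methoxymethoxy)-3,5-bis(3-methylbut-2-enyl)phenyl]ethanone; 14 methyl 2,2-dimethyl-2H-chromene-6-carboxylate
Product: 15 1-[2-bromo-4-(methoxymethoxy)-3,5-bis(3-methylbut-2-enyl)phenyl]-3-(2,2-dimethyl-2H-chromen-6-yl)propane-1,3-dione
Conditions: NaH (3 equiv), THF, reflux; then AcOH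
Reagents that add atoms: none
Why: In this crossed Claisen condensation the sodium enolate of methyl ketone 7 is acylated at carbon by the non-enolisable ester 14 to form the C2–C3 bond, and deprotonation of the 1,3-diketone drives the equilibrium.

**Step 7**
Reactants: 15 1-[2-bromo-4-(methoxymethoxy)-3,5-bis(3-methylbut-2-enyl)phenyl]-3-(2,2-dimethyl-2H-chromen-6-yl)propane-1,3-dione
Product: 17 (1S,3S)-3-[2-bromo-4-(methoxymethoxy)-3,5-bis(3-methylbut-2-enyl)phenyl]-1-(2,2-dimethyl-2H-chromen-6-yl)propane-1,3-diol, via hydroxy ketone 16 (not isolated)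
Conditions: RuCl[(S,S)-TsDPEN](p-cymene) (3 mol %), HCO2H/Et3N (5:2), DMF, 40 °C
Reagents that add atoms: none
Why: In this Noyori–Ikariya asymmetric transfer hydrogenation the (S,S)-configured ruthenium hydride should reduce each aryl ketone to the (S)-carbinol by aryl-versus-CH2 differentiation, so C1 of the diol (C2 of the flavanone) is set S and the anti diol results, while mismatched events fall into the syn diastereomers that chromatography should remove and the alkenes, MOM ether and C–Br bond are left alone.

**Step 8**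
Reactants: 17 (1S,3S)-3-[2-bromo-4-(methoxymethoxy)-3,5-bis(3-methylbut-2-enyl)phenyl]-1-(2,2-dimethyl-2H-chromen-6-yl)propane-1,3-diol
Product: 18 (2S,4S)-2-(2,2-dimethyl-2H-chromen-6-yl)-7-(methoxymethoxy)-6,8-bis(3-methylbut-2-enyl)-3,4-dihydro-2H-chromen-4-ol
Conditions: Pd2(dba)3 (2.5 mol %), 2-(di-tert-butylphosphino)-1,1'-binaphthyl (6 mol %), Cs2CO3, toluene, 80 °C
Reagents that add atoms: none
Why: This is a Buchwald–Hartwig-type intramolecular aryl etherification: the C8a–Br bond adds oxidatively to zerovalent palladium carrying the bulky di-tert-butylbiaryl phosphine, Cs2CO3 turns the C2 hydroxyl into an alkoxide that displaces bromide on divalent palladium, and C–O reductive elimination forms O1–C8a. The closest known reaction is the palladium-catalysed cyclisation of 3-(2-bromoaryl)-1-arylpropan-1-ols to 2-arylchromans, which keeps the carbinol configuration. Ring C closes as a six-membered ring by reductive elimination from a seven-membered aryl(alkoxo)palladium chelate (Pd, C8a, C4a, C4, C3, C2, O). No stereocentre is made, since neither the C2–O nor the C4–O bond is broken, so (1S,3S) in 17 maps onto (2S,4S) in 18. The C2 hydroxyl must react in preference to the C4 hydroxyl and the alkenes, which the substrate secures because coupling at the C4 oxygen would need a four-membered benzoxete and a Heck insertion of the C8 prenyl group would need a four-membered exo or five-membered endo closure. Reductive elimination must also outrun beta-hydride elimination of the secondary alkoxide, which the bulky electron-rich ligand and the two ortho substituents flanking C8a should favour.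

**Step 9**
Reactants: 18 (2S,4S)-2-(2,2-dimethyl-2H-chromen-6-yl)-7-(methoxymethoxy)-6,8-bis(3-methylbut-2-enyl)-3,4-dihydro-2H-chromen-4-ol
Product: 19 (2S)-2-(2,2-dimethyl-2H-chromen-6-yl)-7-(methoxymethoxy)-6,8-bis(3-methylbut-2-enyl)-2,3-dihydro-4H-chromen-4-one
Conditions: Dess–Martin periodinane, NaHCO3, CH2Cl2, 0 °C → rt
Reagents that add atoms: none
Why: Dess–Martin oxidation of the benzylic C4 alcohol to the aryl ketone under buffered, non-basic conditions should leave the prenyl and chromene alkenes, the MOM ether and the C2 stereocentre untouched.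

**Step 10**
Reactants: 19 (2S)-2-(2,2-dimethyl-2H-chromen-6-yl)-7-(methoxymethoxy)-6,8-bis(3-methylbut-2-enyl)-2,3-dihydro-4H-chromen-4-one
Product: 20 (2S)-2-(2,2-dimethyl-2H-chromen-6-yl)-7-hydroxy-6,8-bis(3-methylbut-2-enyl)-2,3-dihydro-4H-chromen-4-one (target flavanone)
Conditions: HCl (3 M aq.), MeOH, 40 °C
Reagents that add atoms: none
Why: Acid-catalysed acetal exchange removes the MOM group as dimethoxymethane under conditions mild enough that the ortho-prenyl phenol should not cyclise to a chroman and the flavanone should not open at O1–C2, so C2 stays S.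

**Compound list**
1 | 1-(2-bromo-4-hydroxyphenyl)ethanone | CC(=O)c1ccc(O)cc1Br | starting material
2 | 1-(2-bromo-4-hydroxy-5-iodophenyl)ethanone (not isolated) | CC(=O)c1cc(I)c(O)cc1Br | intermediate
3 | 1-(2-bromo-4-hydroxy-3,5-diiodophenyl)ethanone | CC(=O)c1cc(I)c(O)c(I)c1Br | intermediate
4 | 1-[2-bromo-3,5-diiodo-4-(methoxymethoxy)phenyl]ethanone | CC(=O)c1cc(I)c(OCOC)c(I)c1Br | intermediate
5 | tributyl(3-methylbut-2-enyl)stannane | CCCC[Sn](CCCC)(CCCC)CC=C(C)C | starting material
6 | 1-[2-bromo-3-iodo-4-(methoxymethoxy)-5-(3-methylbut-2-enyl)phenyl]ethanone (not isolated) | CC(=O)c1cc(CC=C(C)C)c(OCOC)c(I)c1Br | intermediate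
7 | 1-[2-bromo-4-(methoxymethoxy)-3,5-bis(3-methylbut-2-enyl)phenyl]ethanone | CC(=O)c1cc(CC=C(C)C)c(OCOC)c(CC=C(C)C)c1Br | intermediate
8 | methyl 4-hydroxybenzoate | COC(=O)c1ccc(O)cc1 | starting material
9 | 3-chloro-3-methylbut-1-yne | CC(C)(Cl)C#C | starting material
10 | methyl 4-[(2-methylbut-3-yn-2-yl)oxy]benzoate | COC(=O)c1ccc(OC(C)(C)C#C)cc1 | intermediate
11 | methyl 3-(3-methylbuta-1,2-dienyl)-4-oxocyclohexa-1,5-diene-1-carboxylate (not isolated) | COC(=O)C1=CC(C=C=C(C)C)C(=O)C=C1 | intermediate
12 | methyl 4-hydroxy-3-(3-methylbuta-1,2-dienyl)benzoate (not isolated) | COC(=O)c1ccc(O)c(C=C=C(C)C)c1 | intermediate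
13 | methyl (3Z)-3-(3-methylbut-2-enylidene)-4-oxocyclohexa-1,5-diene-1-carboxylate (not isolated) | COC(=O)C1=C/C(=C/C=C(C)C)C(=O)C=C1 | intermediate
14 | methyl 2,2-dimethyl-2H-chromene-6-carboxylate | COC(=O)c1ccc2c(c1)C=CC(C)(C)O2 | intermediate
15 | 1-[2-bromo-4-(methoxymethoxy)-3,5-bis(3-methylbut-2-enyl)phenyl]-3-(2,2-dimethyl-2H-chromen-6-yl)propane-1,3-dione | O=C(CC(=O)c1cc(CC=C(C)C)c(OCOC)c(CC=C(C)C)c1Br)c1ccc2c(c1)C=CC(C)(C)O2 | intermediate
16 | (3S)-3-[2-bromo-4-(methoxymethoxy)-3,5-bis(3-methylbut-2-enyl)phenyl]-1-(2,2-dimethyl-2H-chromen-6-yl)-3-hydroxypropan-1-one (not isolated) | O=C(C[C@H](O)c1cc(CC=C(C)C)c(OCOC)c(CC=C(C)C)c1Br)c1ccc2c(c1)C=CC(C)(C)O2 | intermediate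
17 | (1S,3S)-3-[2-bromo-4-(methoxymethoxy)-3,5-bis(3-methylbut-2-enyl)phenyl]-1-(2,2-dimethyl-2H-chromen-6-yl)propane-1,3-diol | O[C@H](c1ccc2c(c1)C=CC(C)(C)O2)C[C@H](O)c1cc(CC=C(C)C)c(OCOC)c(CC=C(C)C)c1Br | intermediate
18 | (2S,4S)-2-(2,2-dimethyl-2H-chromen-6-yl)-7-(methoxymethoxy)-6,8-bis(3-methylbut-2-enyl)-3,4-dihydro-2H-chromen-4-ol | COCOc1c(CC=C(C)C)cc2c(c1CC=C(C)C)O[C@H](c1ccc3c(c1)C=CC(C)(C)O3)C[C@@H]2O | intermediate
19 | (2S)-2-(2,2-dimethyl-2H-chromen-6-yl)-7-(methoxymethoxy)-6,8-bis(3-methylbut-2-enyl)-2,3-dihydro-4H-chromen-4-one | COCOc1c(CC=C(C)C)cc2c(c1CC=C(C)C)O[C@H](c1ccc3c(c1)C=CC(C)(C)O3)CC2=O | intermediate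
20 | (2S)-2-(2,2-dimethyl-2H-chromen-6-yl)-7-hydroxy-6,8-bis(3-methylbut-2-enyl)-2,3-dihydro-4H-chromen-4-one (target flavanone) | CC(C)=CCc1cc2c(c(CC=C(C)C)c1O)O[C@H](c1ccc3c(c1)C=CC(C)(C)O3)CC2=O | target

**Totals**
Total step count: 10. Longest linear sequence: 8 steps (steps 1, 2, 3, 6, 7, 8, 9, 10 from compound 1).

**Steps most likely to fail**

Step 8 (ring C closure). The palladium-bound secondary alkoxide may undergo beta-hydride elimination, which would oxidise C2, reduce the C8a–Br bond and, if reversible, erode the C2 configuration. The C4 alkoxide may also bind the arylpalladium centre in a five-membered chelate and lose hydride in the same way. Oxidative addition at the doubly ortho-substituted bromide may also be slow, with the diol sequestering the catalyst. The fallback makes the same O1–C8a bond with copper and an iodide instead of palladium and a bromide. It sets out from 17: halogen exchange (NaI, CuI, trans-N,N'-dimethylcyclohexane-1,2-diamine, dioxane, 110 °C; aromatic Finkelstein reaction) should give (1S,3S)-1-(2,2-dimethyl-2H-chromen-6-yl)-3-[2-iodo-4-(methoxymethoxy)-3,5-bis(3-methylbut-2-enyl)phenyl]propane-1,3-diol F1. Ullmann-type intramolecular etherification (CuI, 3,4,7,8-tetramethyl-1,10-phenanthroline, Cs2CO3, toluene, 110 °C) should then close the ring with retention, since copper alkoxides have no ready beta-hydride elimination path. The route is rejoined at 18.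

Step 3 (double prenylation). The allyl unit may be transferred through its tertiary terminus, giving a 1,1-dimethylallyl group. The second coupling at the C3 iodide, between Br and OMOM, may be sluggish and call for temperatures at which the C–Br bond starts to couple. The fallback transfers a plain allyl group and builds the prenyl terminus afterwards. It sets out from 4: Stille coupling with allyltributylstannane (Pd2(dba)3, AsPh3, DMF, 50 °C), which has no regiochemical ambiguity and transmetalates faster, should give 1-[2-bromo-4-(methoxymethoxy)-3,5-bis(prop-2-enyl)phenyl]ethanone F2. Olefin cross-metathesis in 2-methylbut-2-ene with the second-generation Grubbs catalyst RuCl2(=CHPh)(PCy3)(H2IMes) at 40 °C should convert both allyl groups into prenyl groups. The route is rejoined at 7.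

Step 7 (double asymmetric reduction). The strongly enolised, electron-rich diketone may resist hydride transfer, or the second reduction may run with poor catalyst control, so that C2 is set incompletely. The fallback makes the C2–C3 bond and the C2 stereocentre together by an enantioselective aldol addition; it sets out from 7 and 14 and rejoins the route at 19. Reduction of 14 with i-Bu2AlH (CH2Cl2, –78 °C) should give (2,2-dimethyl-2H-chromen-6-yl)methanol F3, and MnO2 (CH2Cl2, rt) should oxidise it to 2,2-dimethyl-2H-chromene-6-carbaldehyde F4. Enolisation of 7 with (+)-Ipc2BCl and Et3N (Et2O, –78 °C) and addition to F4 is a diisopinocampheylboron-mediated aldol addition. Attack on the si face of the aldehyde is expected; the antipodal reagent is used if a model aldol shows the opposite sense. The aldol addition should give (3S)-1-[2-bromo-4-(methoxymethoxy)-3,5-bis(3-methylbut-2-enyl)phenyl]-3-(2,2-dimethyl-2H-chromen-6-yl)-3-hydroxypropan-1-one F5. Narasaka–Prasad reduction (Et2BOMe, NaBH4, THF/MeOH, –78 °C) should then give the syn diol (1S,3R)-3-[2-bromo-4-(methoxymethoxy)-3,5-bis(3-methylbut-2-enyl)phenyl]-1-(2,2-dimethyl-2H-chromen-6-yl)propane-1,3-diol F6. Under the conditions of step 8, this diol should cyclise to (2S,4R)-2-(2,2-dimethyl-2H-chromen-6-yl)-7-(methoxymethoxy)-6,8-bis(3-methylbut-2-enyl)-3,4-dihydro-2H-chromen-4-ol F7, the C4 epimer of 18, and Dess–Martin oxidation of that chromanol then gives 19.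

**Further compounds**
F1 | step 8 | (1S,3S)-1-(2,2-dimethyl-2H-chromen-6-yl)-3-[2-iodo-4-(methoxymethoxy)-3,5-bis(3-methylbut-2-enyl)phenyl]propane-1,3-diol | O[C@H](c1ccc2c(c1)C=CC(C)(C)O2)C[C@H](O)c1cc(CC=C(C)C)c(OCOC)c(CC=C(C)C)c1I
F2 | step 3 | 1-[2-bromo-4-(methoxymethoxy)-3,5-bis(prop-2-enyl)phenyl]ethanone | CC(=O)c1cc(CC=C)c(OCOC)c(CC=C)c1Br
F3 | step 7 | (2,2-dimethyl-2H-chromen-6-yl)methanol | OCc1ccc2c(c1)C=CC(C)(C)O2
F4 | step 7 | 2,2-dimethyl-2H-chromene-6-carbaldehyde | O=Cc1ccc2c(c1)C=CC(C)(C)O2
F5 | step 7 | (3S)-1-[2-bromo-4-(methoxymethoxy)-3,5-bis(3-methylbut-2-enyl)phenyl]-3-(2,2-dimethyl-2H-chromen-6-yl)-3-hydroxypropan-1-one | O[C@H](c1ccc2c(c1)C=CC(C)(C)O2)CC(=O)c1cc(CC=C(C)C)c(OCOC)c(CC=C(C)C)c1Br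
F6 | step 7 | (1S,3R)-3-[2-bromo-4-(methoxymethoxy)-3,5-bis(3-methylbut-2-enyl)phenyl]-1-(2,2-dimethyl-2H-chromen-6-yl)propane-1,3-diol | O[C@H](c1ccc2c(c1)C=CC(C)(C)O2)C[C@@H](O)c1cc(CC=C(C)C)c(OCOC)c(CC=C(C)C)c1Br
F7 | step 7 | (2S,4R)-2-(2,2-dimethyl-2H-chromen-6-yl)-7-(methoxymethoxy)-6,8-bis(3-methylbut-2-enyl)-3,4-dihydro-2H-chromen-4-ol | COCOc1c(CC=C(C)C)cc2c(c1CC=C(C)C)O[C@H](c1ccc3c(c1)C=CC(C)(C)O3)C[C@H]2O
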